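The numbers in the tables were computed for an exercise; the scatter is artificial.

**Late stretch.** Late in the red flask, from 10.0 h to 25.0 h, Jh gains 4 percentage points while 30% of Ja is still there, so something other than Ja is slowing it. I therefore count Ja half-lives: the logarithm to base two of Ja charged over Ja left. Treating Ja as pseudo-first-order, which sets aside the fall of Jc, equal counts mean equal doses of working catalyst. Ja starts at half of the Ja and Jb together charged, and in the red readings Ja plus Jh stays near that, so Jh gives the count.

| setting | red | grey | flask |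
|---|---|---|---|
| Ja | 0.54 M | 0.54 M | 0.54 M |
| Jb | 0.54 M | 0.54 M | 0.54 M |
| Jc | 1 equiv | 1 equiv | 1.00 equiv |
| Jd | 15 mol% | 15 mol% | 15 mol% |
| Jf | 58 mM | 58 mM | 58 mM |
| Jg | 64 mM | 64 mM | 64 mM |
| temperature | −20 °C | −25 °C | −20 °C |
| remark | the very flask that is asked about, followed so far | run made earlier |  |
| time |  |  | 40 h |

- red (time / h: Jh / %, Ja / %): 2.00: 7, 42; 4.00: 12, 44; 10.0: 15, 36; 25.0: 19, 30
- grey (time / h: Jh / %, Ja / %): 2.00: 2, 49; 4.00: 5, 44; 10.0: 8, 37; 25.0: 19, 32

(readings scatter by 1.5 percentage points)

- Jd is single-handed; Ja and Jb are mirror images of each other, charged as a racemate, each of them at the stated concentration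
- removed Jh is counted in
- the analysis behind the earlier runs scatters by 1.5 percentage points, standard deviation
- additions bring no volume worth counting

- dawn: at 40 h take out 90% of the Jh then present, then wait 40 h
- spring: at 40 h add Jd, 100% of the amount charged, then wait 40 h
- noon: at 40 h raise the temperature by 10 K, then wait 40 h
- autumn: at 40 h add Jc, 100% of the amount charged, then wait 40 h
- summer: change nothing and wait 40 h more

- Jh, in percent of the Ja and Jb together first charged, at 40 h
- the remedy with the largest gain of Jh, or "none" below 2 percentage points (dawn / spring / noon / autumn / summer / none)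
- Jh present, with what was taken out counted in, in percent of the Ja and Jb together first charged, after dawn
- Jh present, with what was taken out counted in, in percent of the Ja and Jb together first charged, after summer

**What matters.** The reading at 2.00 h does not enter my reckoning. I leave out the grey run at −25 °C, as the red flask is this flask at its own −20 °C. The reading at 25.0 h enters both the count and its slope, and its scatter is 1.5 points. The slowing is the other number to know: if the count stops there, Jh stays at 19%, and if the last stretch's gain repeats, Jh reaches 22.5%.

**The number.** From Jh the count is 0.396, 0.515 and 0.690 at 4.00 h, 10.0 h and 25.0 h. Its hourly gain fell by a factor of 1.70 between the last two stretches. Given the scatter, I round that factor to 2 and give the equally long stretch to 40 h half the last gain. That makes the Ja half-life count 0.777, which means 20.8% Jh. The count is below one, so Ja remains to be turned over. A falling dose of working catalyst is what added Jd would make up, so I choose spring.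

**The forecast.** The forecast gives 20.5%, 22% after dawn and 22% after summer, and it chooses spring: “Fresh Jd should give a new burst”.

**The flask.** The flask gives 20.9%, 25.0% after dawn and 25.0% after summer, and spring adds 18 points. Its 58% of Ja left is a count of 0.786, beside my 0.777.

    Jc + Jd + Ja → Jd + Jh (k = 0.00276 L² mol⁻² s⁻¹, Ea = 42.0 kJ mol⁻¹)
    Jc + Jd + Jb → Jd + Jj (k = 2.29 × 10⁻⁴ L² mol⁻² s⁻¹, Ea = 44.0 kJ mol⁻¹)
    Jd ⇌ Je (K = 10.4, k = 4.50 × 10⁻⁵ s⁻¹, Ea = 72.0 kJ mol⁻¹, ΔH = −67.0 kJ mol⁻¹)
    Jd + Jf ⇌ Jk (K = 7.00 L mol⁻¹, k = 0.0215 L mol⁻¹ s⁻¹, Ea = 53.0 kJ mol⁻¹, ΔH = −23.0 kJ mol⁻¹)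
    Jd + Jg → Jm (k = 0.161 L mol⁻¹ s⁻¹, Ea = 56.0 kJ mol⁻¹)
    (constants at −20 °C)

Of the turnover up to 40.0 h, half of the loss of Jd with Jg to Jm is done by 1.22 min, and half of the making of Jh by 5.22 h, far later. At 40.0 h Jm holds 79.0% of the catalyst charged. With 4.00 equiv of Jc, Jm holds the same 79.0%, so I multiply my count by the Jc ratio, which gives 44.2% Jh, and that flask stands at 45.6%.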